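**Retrosynthetic overview**

1. Garcinoic acid 23 comes from its O-methyl ether 22 by thiolate demethylation, and 22 from the C13′ alcohol 20 (MnO2, then Pinnick). C13′ is carried as a silyl ether because the hydride desulfonylation would not spare an ester.
2. The C5′–C6′ bond joins the chroman allylic bromide 11 (C1′–C5′) to the geranyl-derived sulfone 16 (C6′–C13′), followed by Pd/hydride desulfonylation. Both partners get their E-CH2X terminus by SeO2 oxidation of an E-methyl group.
3. Chroman 8 comes from bromo alcohol 7 by palladium-catalysed O1–C8a etherification. The dihydropyran ring is the only ring formed; the benzene ring is bought with aniline 1.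
4. 7 comes from (R)-linalool 5 and dihalide 4 by hydroboration/B-alkyl Suzuki coupling (C4–C4a). 4 comes from 4-methoxy-2-methylaniline 1 by iodination and Sandmeyer bromination.
5. Feature: the quaternary stereocentre C2, with its methyl group, O1, C3–C4 and C1′–C5′, is the carbinol carbon of (R)-linalool with its vinyl and homoprenyl arms. C2 is therefore bought and never touched; only the O1–C8a bond of the pyran ring is missing.

Key step: step 4

Assumption: (R)-(−)-linalool of high enantiomeric purity is taken as the commercial material, and its tertiary hydroxyl is carried unprotected through the hydroboration (a slight excess of 9-BBN covers any B–H consumed at oxygen).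

**Route**

Step 1
Reactants: 1 4-methoxy-2-methylaniline
Product: 2 2-iodo-4-methoxy-6-methylaniline
Conditions: NIS (1.05 equiv), MeCN, 0 °C → rt, dark
Reagents that add atoms: N-iodosuccinimide, O=C1CCC(=O)N1I
Why: Electrophilic aromatic iodination, in which the free amino group is the strongest director and its only open ortho/para position is C6, so iodine should enter there and not ortho to the methoxy group.

Step 2
Reactants: 2 2-iodo-4-methoxy-6-methylaniline
Product: 4 2-bromo-1-iodo-5-methoxy-3-methylbenzene, via diazonium bromide 3 (not isolated)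
Conditions: NaNO2, 48% aq. HBr, MeCN/H2O, 0 °C; then CuBr (0.3 equiv), 48% aq. HBr, 60 °C
Reagents that add atoms: hydrobromic acid, Br; copper(I) bromide, [Cu]Br
Why: Sandmeyer reaction, in which diazotisation and copper-mediated bromine transfer to the aryl radical replace NH2 by Br at the same carbon while the iodide, methyl and methoxy groups stay in place.

Step 3
Reactants: 5 (R)-linalool; 4 2-bromo-1-iodo-5-methoxy-3-methylbenzene
Product: 7 (R)-1-(2-bromo-5-methoxy-3-methylphenyl)-3,7-dimethyloct-6-en-3-ol, via B-alkyl-9-BBN adduct 6 (not isolated)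
Conditions: 5 (1.2 equiv), 9-BBN (0.5 M in THF, 1.4 equiv), THF, 0 °C → rt; then 4 (1.0 equiv), Pd(dppf)Cl2·CH2Cl2 (5 mol %), AsPh3 (5 mol %), Cs2CO3 (3 equiv), DMF/THF/H2O, rt
Reagents that add atoms: none
Why: 9-BBN hydroborates the monosubstituted vinyl group anti-Markovnikov much faster than the trisubstituted alkene, and the B-alkyl Suzuki–Miyaura coupling should then occur at C–I because oxidative addition there is far faster than at the doubly ortho-flanked C–Br bond; the carbinol stereocentre takes no part.

Step 4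
Reactants: 7 (R)-1-(2-bromo-5-methoxy-3-methylphenyl)-3,7-dimethyloct-6-en-3-ol
Product: 8 (R)-6-methoxy-2,8-dimethyl-2-(4-methylpent-3-en-1-yl)chromane
Conditions: Pd(OAc)2 (3 mol %), 2-(di-tert-butylphosphino)-1,1′-binaphthyl (4 mol %), Cs2CO3 (1.5 equiv), toluene, 80 °C
Reagents that add atoms: none
Why: Pd(0) inserts into the hindered aryl C–Br bond, the caesium alkoxide of the tertiary carbinol replaces bromide on palladium to give a seven-membered oxapalladacycle, and C–O reductive elimination, driven by the bulky di-tert-butyl biaryl phosphine, forms O1–C8a. The closest known reaction type is the Buchwald–Hartwig intramolecular etherification of ortho-haloaryl alkanols, which is established for tertiary alcohols giving 2,2-disubstituted chromans. The dihydropyran ring is closed by this intramolecular O-arylation, the tethered oxygen bonding to the ring carbon that carried bromine, so the new six-membered ring is fused to the existing benzene ring. No stereocentre is created, and C2 keeps the (R) configuration of linalool because none of its four bonds is broken. The step needs C–O reductive elimination to outrun hydrodebromination and insertion of the remote alkene; the carbinol carbon has no hydrogen for β-hydride elimination, the two ortho substituents speed up reductive elimination, and the trisubstituted alkene could insert only through a medium ring.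

Step 5
Reactants: 8 (R)-6-methoxy-2,8-dimethyl-2-(4-methylpent-3-en-1-yl)chromane
Product: 10 (R,E)-5-(6-methoxy-2,8-dimethylchroman-2-yl)-2-methylpent-2-en-1-ol, via over-oxidised enal 9 (not isolated)
Conditions: SeO2 (0.3 equiv), t-BuOOH (70% aq., 3 equiv), salicylic acid (0.1 equiv), CH2Cl2, 0 °C → rt; then NaBH4, MeOH, 0 °C
Reagents that add atoms: selenium dioxide, O=[Se]=O (transfers the oxygen); tert-butyl hydroperoxide, CC(C)(C)OO (terminal oxygen source)
Why: Catalytic SeO2/t-BuOOH allylic oxidation (ene reaction, then [2,3]-sigmatropic shift) functionalises the E-methyl group at the more substituted alkene terminus and returns the (E)-alkene, and borohydride reduces any enal from over-oxidation back to the alcohol.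

Step 6
Reactants: 10 (R,E)-5-(6-methoxy-2,8-dimethylchroman-2-yl)-2-methylpent-2-en-1-ol
Product: 11 (R)-2-[(E)-5-bromo-4-methylpent-3-en-1-yl]-6-methoxy-2,8-dimethylchromane
Conditions: CBr4, PPh3, CH2Cl2, 0 °C; used without delay
Reagents that add atoms: carbon tetrabromide, BrC(Br)(Br)Br
Why: Appel bromination replaces the primary allylic hydroxyl by bromide through SN2 displacement of the oxyphosphonium group under neutral conditions that should leave the alkene geometry and the aryl ethers untouched.

Step 7
Reactants: 12 geranyl bromide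
Product: 13 geranyl phenyl sulfone
Conditions: PhSO2Na (1.3 equiv), DMF, rt
Reagents that add atoms: sodium benzenesulfinate, [Na+].[O-]S(=O)c1ccccc1
Why: SN2 S-alkylation of the ambident sulfinate by the primary allylic bromide in a dipolar aprotic solvent should give the sulfone with the (E)-alkene intact.

Step 8
Reactants: 13 geranyl phenyl sulfone
Product: 15 (2E,6E)-2,6-dimethyl-8-(phenylsulfonyl)octa-2,6-dien-1-ol, via over-oxidised enal 14 (not isolated)
Conditions: SeO2 (0.3 equiv), t-BuOOH (70% aq., 3 equiv), salicylic acid (0.1 equiv), CH2Cl2, 0 °C → rt; then NaBH4, MeOH, 0 °C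
Reagents that add atoms: selenium dioxide, O=[Se]=O (transfers the oxygen); tert-butyl hydroperoxide, CC(C)(C)OO (terminal oxygen source)
Why: The same SeO2 allylic oxidation attacks the electron-rich distal alkene, not the one deactivated by the neighbouring sulfonyl group, and oxidises its E-methyl group to the (E)-allylic alcohol.

Step 9
Reactants: 15 (2E,6E)-2,6-dimethyl-8-(phenylsulfonyl)octa-2,6-dien-1-ol
Product: 16 tert-butyl{[(2E,6E)-2,6-dimethyl-8-(phenylsulfonyl)octa-2,6-dien-1-yl]oxy}dimethylsilane
Conditions: TBSCl, imidazole, CH2Cl2, rt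
Reagents that add atoms: tert-butyldimethylsilyl chloride, CC(C)(C)[Si](C)(C)Cl
Why: Standard imidazole-promoted silylation of a primary alcohol gives an ether that is stable to butyllithium and to the hydride of step 11.

Step 10
Reactants: 16 tert-butyl{[(2E,6E)-2,6-dimethyl-8-(phenylsulfonyl)octa-2,6-dien-1-yl]oxy}dimethylsilane; 11 (R)-2-[(E)-5-bromo-4-methylpent-3-en-1-yl]-6-methoxy-2,8-dimethylchromane
Product: 18 (2R)-2-[(3E,7E,11E)-13-(tert-butyldimethylsilyloxy)-4,8,12-trimethyl-6-(phenylsulfonyl)trideca-3,7,11-trien-1-yl]-6-methoxy-2,8-dimethylchromane (both C6′ epimers), via lithiated sulfone 17 (not isolated)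
Conditions: 16 (1.1 equiv), n-BuLi (1.1 equiv), THF, −78 °C; then 11 (1.0 equiv) in THF, −78 → −20 °C
Reagents that add atoms: none
Why: Deprotonation next to the sulfone gives a sulfonyl-stabilised allyl anion that alkylates at its α-carbon with the primary allylic bromide by SN2 (allyl sulfone coupling of the Biellmann/Julia type) to form C5′–C6′; the new stereocentre at C6′ is not controlled and is removed in step 11.

Step 11
Reactants: 18 (2R)-2-[(3E,7E,11E)-13-(tert-butyldimethylsilyloxy)-4,8,12-trimethyl-6-(phenylsulfonyl)trideca-3,7,11-trien-1-yl]-6-methoxy-2,8-dimethylchromane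
Product: 19 tert-butyl{[(2E,6E,10E)-13-[(R)-6-methoxy-2,8-dimethylchroman-2-yl]-2,6,10-trimethyltrideca-2,6,10-trien-1-yl]oxy}dimethylsilane
Conditions: Pd(dppp)Cl2 (10 mol %), LiBHEt3 (2.5 equiv), THF, 0 °C
Reagents that add atoms: none
Why: Palladium-catalysed reductive desulfonylation, in which Pd(0) ionises the allylic sulfone to a syn π-allyl complex and hydride is delivered to the less substituted terminus C6′, so the C7′=C8′ alkene should stay in place with E geometry while the silyl and aryl ethers are inert to the hydride.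

Step 12
Reactants: 19 tert-butyl{[(2E,6E,10E)-13-[(R)-6-methoxy-2,8-dimethylchroman-2-yl]-2,6,10-trimethyltrideca-2,6,10-trien-1-yl]oxy}dimethylsilane
Product: 20 (2E,6E,10E)-13-[(R)-6-methoxy-2,8-dimethylchroman-2-yl]-2,6,10-trimethyltrideca-2,6,10-trien-1-ol
Conditions: TBAF, THF, 0 °C → rt
Reagents that add atoms: none
Why: Fluoride-driven desilylation frees the primary allylic alcohol without affecting the alkenes or the aryl methyl ether.

Step 13
Reactants: 20 (2E,6E,10E)-13-[(R)-6-methoxy-2,8-dimethylchroman-2-yl]-2,6,10-trimethyltrideca-2,6,10-trien-1-ol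
Product: 21 (2E,6E,10E)-13-[(R)-6-methoxy-2,8-dimethylchroman-2-yl]-2,6,10-trimethyltrideca-2,6,10-trienal
Conditions: activated MnO2 (excess), CH2Cl2, rt
Reagents that add atoms: none
Why: Manganese dioxide oxidises allylic alcohols selectively to enals with retention of the E geometry and should not touch the isolated alkenes or the benzylic positions.

Step 14
Reactants: 21 (2E,6E,10E)-13-[(R)-6-methoxy-2,8-dimethylchroman-2-yl]-2,6,10-trimethyltrideca-2,6,10-trienal
Product: 22 (2E,6E,10E)-13-[(R)-6-methoxy-2,8-dimethylchroman-2-yl]-2,6,10-trimethyltrideca-2,6,10-trienoic acid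
Conditions: NaClO2, NaH2PO4, 2-methyl-2-butene (large excess), t-BuOH/H2O, 0 °C → rt
Reagents that add atoms: sodium chlorite, [Na+].[O-]Cl=O
Why: Pinnick oxidation converts the enal into the acid without isomerising the alkene, and the excess 2-methyl-2-butene traps hypochlorous acid before it can chlorinate the alkenes or the electron-rich arene.

Step 15
Reactants: 22 (2E,6E,10E)-13-[(R)-6-methoxy-2,8-dimethylchroman-2-yl]-2,6,10-trimethyltrideca-2,6,10-trienoic acid
Product: 23 garcinoic acid, (2E,6E,10E)-13-[(R)-6-hydroxy-2,8-dimethylchroman-2-yl]-2,6,10-trimethyltrideca-2,6,10-trienoic acid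
Conditions: NaSEt (6 equiv), DMF, 120 °C, argon; then aq. HCl to pH 3, 0 °C
Reagents that add atoms: none
Why: Thiolate SN2 demethylation, in which the acid is first converted into its carboxylate (a poor Michael acceptor) and ethanethiolate then attacks the O-methyl carbon, the only unhindered sp3 carbon on an ether oxygen since the other one is the tertiary C2, while the isolated trisubstituted alkenes do not react.

**Compound list**

1 | 4-methoxy-2-methylaniline | COc1ccc(N)c(C)c1 | starting material
2 | 2-iodo-4-methoxy-6-methylaniline | COc1cc(C)c(N)c(I)c1 | intermediate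
3 | 2-iodo-4-methoxy-6-methylbenzenediazonium bromide | COc1cc(C)c([N+]#N)c(I)c1.[Br-] | intermediate (not isolated)
4 | 2-bromo-1-iodo-5-methoxy-3-methylbenzene | COc1cc(C)c(Br)c(I)c1 | intermediate
5 | (R)-linalool, (R)-3,7-dimethylocta-1,6-dien-3-ol | CC(C)=CCC[C@@](C)(O)C=C | starting material
6 | 9-[(S)-3-hydroxy-3,7-dimethyloct-6-en-1-yl]-9-borabicyclo[3.3.1]nonane (same spatial arrangement as 5; descriptor changes by CIP rank only) | CC(C)=CCC[C@@](C)(O)CCB1C2CCCC1CCC2 | intermediate (not isolated)
7 | (R)-1-(2-bromo-5-methoxy-3-methylphenyl)-3,7-dimethyloct-6-en-3-ol | COc1cc(C)c(Br)c(CC[C@](C)(O)CCC=C(C)C)c1 | intermediate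
8 | (R)-6-methoxy-2,8-dimethyl-2-(4-methylpent-3-en-1-yl)chromane | COc1cc(C)c2O[C@](C)(CCC=C(C)C)CCc2c1 | intermediate
9 | (R,E)-5-(6-methoxy-2,8-dimethylchroman-2-yl)-2-methylpent-2-enal | COc1cc(C)c2O[C@](C)(CC/C=C(\C)C=O)CCc2c1 | intermediate (not isolated; over-oxidation product returned to 10)
10 | (R,E)-5-(6-methoxy-2,8-dimethylchroman-2-yl)-2-methylpent-2-en-1-ol | COc1cc(C)c2O[C@](C)(CC/C=C(\C)CO)CCc2c1 | intermediate
11 | (R)-2-[(E)-5-bromo-4-methylpent-3-en-1-yl]-6-methoxy-2,8-dimethylchromane | COc1cc(C)c2O[C@](C)(CC/C=C(\C)CBr)CCc2c1 | intermediate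
12 | geranyl bromide, (E)-1-bromo-3,7-dimethylocta-2,6-diene | CC(C)=CCC/C(C)=C/CBr | starting material
13 | geranyl phenyl sulfone, {[(E)-3,7-dimethylocta-2,6-dien-1-yl]sulfonyl}benzene | CC(C)=CCC/C(C)=C/CS(=O)(=O)c1ccccc1 | intermediate
14 | (2E,6E)-2,6-dimethyl-8-(phenylsulfonyl)octa-2,6-dienal | O=C/C(C)=C/CC/C(C)=C/CS(=O)(=O)c1ccccc1 | intermediate (not isolated; over-oxidation product returned to 15)
15 | (2E,6E)-2,6-dimethyl-8-(phenylsulfonyl)octa-2,6-dien-1-ol | OC/C(C)=C/CC/C(C)=C/CS(=O)(=O)c1ccccc1 | intermediate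
16 | tert-butyl{[(2E,6E)-2,6-dimethyl-8-(phenylsulfonyl)octa-2,6-dien-1-yl]oxy}dimethylsilane | CC(C)(C)[Si](C)(C)OC/C(C)=C/CC/C(C)=C/CS(=O)(=O)c1ccccc1 | intermediate
17 | α-lithio derivative of sulfone 16 | [Li]C(/C=C(\C)CC/C=C(\C)CO[Si](C)(C)C(C)(C)C)S(=O)(=O)c1ccccc1 | intermediate (not isolated)
18 | (2R)-2-[(3E,7E,11E)-13-(tert-butyldimethylsilyloxy)-4,8,12-trimethyl-6-(phenylsulfonyl)trideca-3,7,11-trien-1-yl]-6-methoxy-2,8-dimethylchromane, both C6′ epimers | COc1cc(C)c2O[C@](C)(CC/C=C(\C)CC(S(=O)(=O)c3ccccc3)/C=C(\C)CC/C=C(\C)CO[Si](C)(C)C(C)(C)C)CCc2c1 | intermediate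
19 | tert-butyl{[(2E,6E,10E)-13-[(R)-6-methoxy-2,8-dimethylchroman-2-yl]-2,6,10-trimethyltrideca-2,6,10-trien-1-yl]oxy}dimethylsilane | COc1cc(C)c2O[C@](C)(CC/C=C(\C)CC/C=C(\C)CC/C=C(\C)CO[Si](C)(C)C(C)(C)C)CCc2c1 | intermediate
20 | (2E,6E,10E)-13-[(R)-6-methoxy-2,8-dimethylchroman-2-yl]-2,6,10-trimethyltrideca-2,6,10-trien-1-ol | COc1cc(C)c2O[C@](C)(CC/C=C(\C)CC/C=C(\C)CC/C=C(\C)CO)CCc2c1 | intermediate
21 | (2E,6E,10E)-13-[(R)-6-methoxy-2,8-dimethylchroman-2-yl]-2,6,10-trimethyltrideca-2,6,10-trienal | COc1cc(C)c2O[C@](C)(CC/C=C(\C)CC/C=C(\C)CC/C=C(\C)C=O)CCc2c1 | intermediate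
22 | (2E,6E,10E)-13-[(R)-6-methoxy-2,8-dimethylchroman-2-yl]-2,6,10-trimethyltrideca-2,6,10-trienoic acid | COc1cc(C)c2O[C@](C)(CC/C=C(\C)CC/C=C(\C)CC/C=C(\C)C(=O)O)CCc2c1 | intermediate
23 | garcinoic acid, (2E,6E,10E)-13-[(R)-6-hydroxy-2,8-dimethylchroman-2-yl]-2,6,10-trimethyltrideca-2,6,10-trienoic acid | C/C(=C\CC/C(C)=C/CC[C@]1(C)CCc2cc(O)cc(C)c2O1)CC/C=C(\C)C(=O)O | target

**Step count**

Total: 15 steps. Longest linear sequence: 12 steps (1, 2, 3, 4, 5, 6, 10, 11, 12, 13, 14, 15, from 4-methoxy-2-methylaniline).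

**Steps most likely to fail**

Step 4. Oxidative addition may stall at the electron-rich, doubly ortho-substituted C–Br bond, or the arylpalladium alkoxide may be reduced (hydrodebromination) before C–O reductive elimination. The fallback sets out from 7 and comes back at 8, changing both the halide and the metal. The alcohol is deprotonated (n-BuLi, THF, −78 °C), bromine is exchanged for lithium (t-BuLi, 2 equiv), and the aryllithium is quenched with 1,2-diiodoethane to give (R)-1-(2-iodo-5-methoxy-3-methylphenyl)-3,7-dimethyloct-6-en-3-ol F1. The same O1–C8a bond is then closed by copper(I)-catalysed Ullmann etherification (CuI, 3,4,7,8-tetramethyl-1,10-phenanthroline, Cs2CO3, toluene, 110 °C). This runs through a copper alkoxide with no palladium hydride pathway and again leaves C2 untouched, arriving at 8.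

Step 3. The tertiary hydroxyl may consume or coordinate the borane, so hydroboration stays incomplete or transmetalation becomes slow, and a long reaction time could erode the iodide/bromide selectivity. The fallback sets out from 5 and 4 and comes back at 7 without any boron chemistry. Heck arylation of the vinyl group under Jeffery conditions (Pd(OAc)2, Bu4NCl, NaHCO3, DMF, 50 °C; β-hydride elimination is possible only towards the aryl-bearing carbon) should give (R,E)-1-(2-bromo-5-methoxy-3-methylphenyl)-3,7-dimethylocta-1,6-dien-3-ol F2. Diimide (2-nitrobenzenesulfonyl hydrazide, Et3N, CH2Cl2, rt) then reduces the 1,2-disubstituted styrenyl alkene in preference to the trisubstituted one and does not touch C–Br, giving 7.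

Step 15. Hot thiolate may add reversibly to the C11′=C12′ enoate and scramble its geometry, and the phenolate formed may oxidise in air during the long heating. The fallback sets out from 20 and comes back at 23, removing the methyl group before the conjugated acid exists. NaSEt in DMF at 120 °C on 20 should give (R)-2-[(3E,7E,11E)-13-hydroxy-4,8,12-trimethyltrideca-3,7,11-trien-1-yl]-2,8-dimethylchroman-6-ol F3. Phenol-selective O-allylation (allyl bromide, K2CO3, acetone) gives (2E,6E,10E)-13-[(R)-6-(allyloxy)-2,8-dimethylchroman-2-yl]-2,6,10-trimethyltrideca-2,6,10-trien-1-ol F4. MnO2 gives (2E,6E,10E)-13-[(R)-6-(allyloxy)-2,8-dimethylchroman-2-yl]-2,6,10-trimethyltrideca-2,6,10-trienal F5, and Pinnick oxidation gives (2E,6E,10E)-13-[(R)-6-(allyloxy)-2,8-dimethylchroman-2-yl]-2,6,10-trimethyltrideca-2,6,10-trienoic acid F6. The allyl group is then taken off at room temperature with Pd(PPh3)4 and morpholine in THF to give 23.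

**Further compounds**

F1 | step 4 | (R)-1-(2-iodo-5-methoxy-3-methylphenyl)-3,7-dimethyloct-6-en-3-ol | COc1cc(C)c(I)c(CC[C@](C)(O)CCC=C(C)C)c1
F2 | step 3 | (R,E)-1-(2-bromo-5-methoxy-3-methylphenyl)-3,7-dimethylocta-1,6-dien-3-ol | COc1cc(C)c(Br)c(/C=C/[C@](C)(O)CCC=C(C)C)c1
F3 | step 15 | (R)-2-[(3E,7E,11E)-13-hydroxy-4,8,12-trimethyltrideca-3,7,11-trien-1-yl]-2,8-dimethylchroman-6-ol | Oc1cc(C)c2O[C@](C)(CC/C=C(\C)CC/C=C(\C)CC/C=C(\C)CO)CCc2c1
F4 | step 15 | (2E,6E,10E)-13-[(R)-6-(allyloxy)-2,8-dimethylchroman-2-yl]-2,6,10-trimethyltrideca-2,6,10-trien-1-ol | C=CCOc1cc(C)c2O[C@](C)(CC/C=C(\C)CC/C=C(\C)CC/C=C(\C)CO)CCc2c1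
F5 | step 15 | (2E,6E,10E)-13-[(R)-6-(allyloxy)-2,8-dimethylchroman-2-yl]-2,6,10-trimethyltrideca-2,6,10-trienal | C=CCOc1cc(C)c2O[C@](C)(CC/C=C(\C)CC/C=C(\C)CC/C=C(\C)C=O)CCc2c1
F6 | step 15 | (2E,6E,10E)-13-[(R)-6-(allyloxy)-2,8-dimethylchroman-2-yl]-2,6,10-trimethyltrideca-2,6,10-trienoic acid | C=CCOc1cc(C)c2O[C@](C)(CC/C=C(\C)CC/C=C(\C)CC/C=C(\C)C(=O)O)CCc2c1
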